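**Retrosynthetic overview**
1. Target ⇒ C9–O bond: late-stage catalytic allylic C–H acyloxylation of the C9-deoxy spiro butenolide with 3-phenylpropanoic acid (new step; makes the ester and sets C9).
2. C9-deoxy butenolide ⇒ side-chain aldehyde + 3-methylfuran-2(5H)-one (vinylogous aldol, then elimination; the butenolide ring is bought ready-made).
3. Aldehyde ⇒ Claisen rearrangement of the (E)-propenyl ether of a spirocyclic cyclopent-1-en-3-ol (C3–O chirality passed on to C1 and C2′), then saturation of the cyclopentene.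
4. Allylic alcohol ⇒ spiro ketone by dehydrogenation, nucleophilic epoxidation (C3–O trans to the 4-methyl) and Wharton transposition.
5. Spiro ketone ⇒ Diels–Alder reaction of isoprene with (S)-3-methyl-2-methylidenecyclopentanone. Ring order: cyclopentane (from 3-methylcyclopentenone), then cyclohexene (Diels–Alder), then the preformed butenolide is attached.

Numbering used below: locants C1–C10 are those of the target's spiro[4.5]decane core in every intermediate (C1 side-chain carbon, C4 methyl carbon, C5 spiro carbon, C7=C8, C9 ester carbon); C2′ is the side-chain stereocentre.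

**Step 1**
Reactants: 1 3-methylcyclopent-2-en-1-one
Product: 3 (2S,3S)-2-[(dimethylamino)methyl]-3-methylcyclopentan-1-one, via bis-enol diphenylsilane 2 (not isolated)
Conditions: Ph2SiH2 (0.55 equiv), CuCl/NaOt-Bu/(S)-p-tol-BINAP (5 mol % each; the ligand antipode that gives the 3S series), toluene, −20 °C; then CH2=NMe2 iodide, CH2Cl2/MeCN, rt; cold 1 M NaOH work-up
Reagents that add atoms: dimethyl(methylidene)ammonium iodide, C=[N+](C)C.[I-]
Why: Buchwald-type copper hydride asymmetric conjugate reduction delivers hydride to one face of the β-carbon under ligand control (sets the methyl-bearing centre, later C4) and leaves the regiodefined silyl enol ether, which undergoes a Mannich reaction with the iminium salt only at the carbon between C=O and CHMe.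

**Step 2**
Reactants: 3 (2S,3S)-2-[(dimethylamino)methyl]-3-methylcyclopentan-1-one
Product: 5 (3S)-3-methyl-2-methylidenecyclopentan-1-one, via methiodide salt 4 (not isolated)
Conditions: MeI, Et2O, rt; then aq K2CO3, CH2Cl2, 0 °C; used at once as a solution
Reagents that add atoms: none
Why: Quaternisation makes trimethylamine a leaving group and mild base effects E1cB (Hofmann-type) elimination of the Mannich salt to the exocyclic enone, leaving the adjacent stereocentre intact.

**Step 3**
Reactants: 5 (3S)-3-methyl-2-methylidenecyclopentan-1-one; 6 isoprene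
Product: 7 (4S,5R)-4,8-dimethylspiro[4.5]dec-7-en-1-one
Conditions: EtAlCl2 (20 mol %), isoprene (5 equiv), CH2Cl2, −78 → −30 °C
Reagents that add atoms: none
Why: Lewis acid catalysed Diels–Alder reaction in which isoprene adds to the exocyclic enone with para orientation (8-methyl) and from the face anti to the neighbouring C4 methyl, so the diene terminus C6 ends trans to that methyl and the spiro centre C5 is fixed.

**Step 4**
Reactants: 7 (4S,5R)-4,8-dimethylspiro[4.5]dec-7-en-1-one
Product: 8 (4S,5R)-4,8-dimethylspiro[4.5]deca-2,7-dien-1-one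
Conditions: IBX, 4-methoxypyridine N-oxide, DMSO, rt
Reagents that add atoms: none
Why: IBX dehydrogenation of a ketone whose only enolisable position is C2 gives the C2=C3 enone without affecting C4 or C5.

**Step 5**
Reactants: 8 (4S,5R)-4,8-dimethylspiro[4.5]deca-2,7-dien-1-one
Product: 9 (2S,3S,4R,5R)-2,3-epoxy-4,8-dimethylspiro[4.5]dec-7-en-1-one
Conditions: 30% H2O2, aq NaOH (cat.), MeOH, 0 °C
Reagents that add atoms: hydrogen peroxide, OO
Why: Weitz–Scheffer nucleophilic epoxidation, in which hydroperoxide adds to C3 anti to the adjacent C4 methyl, so the new C3–O bond is trans to it.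

**Step 6**
Reactants: 9 (2S,3S,4R,5R)-2,3-epoxy-4,8-dimethylspiro[4.5]dec-7-en-1-one
Product: 11 (3R,4R,5S)-4,8-dimethylspiro[4.5]deca-1,7-dien-3-ol, via epoxy hydrazone 10 (not isolated)
Conditions: N2H4·H2O, AcOH (cat.), MeOH, 0 °C → rt, under argon
Reagents that add atoms: none
Why: Wharton transposition, in which the epoxy hydrazone fragments with loss of N2 to the transposed allylic alcohol, keeping the C3–O configuration while C1 becomes an alkene carbon.

**Step 7**
Reactants: 11 (3R,4R,5S)-4,8-dimethylspiro[4.5]deca-1,7-dien-3-ol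
Product: 12 (3R,4R,5S)-3-(allyloxy)-4,8-dimethylspiro[4.5]deca-1,7-diene
Conditions: NaH, allyl bromide, Bu4NI (cat.), THF/DMF, 0 °C → rt
Reagents that add atoms: allyl bromide, C=CCBr
Why: Williamson etherification of the sodium alkoxide with allyl bromide, no stereocentre being touched.

**Step 8**
Reactants: 12 (3R,4R,5S)-3-(allyloxy)-4,8-dimethylspiro[4.5]deca-1,7-diene
Product: 14 (2S)-2-[(1R,4S,5R)-4,8-dimethylspiro[4.5]deca-2,7-dien-1-yl]propanal, via (E)-propenyl ether 13 (not isolated)
Conditions: [Ir(cod)Cl]2 (1 mol %), PCy3, NaBPh4, CH2Cl2/acetone, rt; then PPh3, toluene, 110 °C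
Reagents that add atoms: none
Why: Iridium-catalysed isomerisation of the allyl ether to the (E)-propenyl ether followed by Claisen rearrangement, in which the suprafacial [3,3] shift puts the new C1–C2′ bond on the face that carried the C3 oxygen (trans to 4-Me, giving 1R) and the boat-like array that turns the propenyl methyl away from the spiro ring gives 2′S.

**Step 9**
Reactants: 14 (2S)-2-[(1R,4S,5R)-4,8-dimethylspiro[4.5]deca-2,7-dien-1-yl]propanal
Product: 15 (2S)-2-[(1R,4S,5R)-4,8-dimethylspiro[4.5]dec-7-en-1-yl]propanal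
Conditions: H2 (1 atm), RhCl(PPh3)3 (5 mol %), benzene/EtOH, rt
Reagents that add atoms: none
Why: Homogeneous hydrogenation with RhCl(PPh3)3 saturates the cis-disubstituted cyclopentene much faster than the trisubstituted cyclohexene and touches neither the aldehyde nor a stereocentre.

**Step 10**
Reactants: 15 (2S)-2-[(1R,4S,5R)-4,8-dimethylspiro[4.5]dec-7-en-1-yl]propanal; 16 3-methylfuran-2(5H)-one
Product: 19 (5Z)-5-{(2S)-2-[(1R,4S,5R)-4,8-dimethylspiro[4.5]dec-7-en-1-yl]propylidene}-3-methylfuran-2(5H)-one, via silyloxyfuran 17 (not isolated), via silyl aldol adduct 18 (not isolated)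
Conditions: 16, TBSOTf, i-Pr2NEt, CH2Cl2, 0 °C; then 15, −78 °C; then DBU, −78 → −20 °C (short contact)
Reagents that add atoms: none
Why: One-pot vinylogous Mukaiyama aldol addition of the silyloxyfuran (through its 5-position) to the aldehyde followed by E1cB loss of silanol gives the thermodynamically favoured (Z)-ylidenebutenolide, with low temperature and brief DBU contact keeping C2′ intact.

**Step 11**
Reactants: 19 (5Z)-5-{(2S)-2-[(1R,4S,5R)-4,8-dimethylspiro[4.5]dec-7-en-1-yl]propylidene}-3-methylfuran-2(5H)-one; 20 3-phenylpropanoic acid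
Product: 21 (1R,4S,5S,9S)-4,8-dimethyl-1-{(2S)-1-[(2Z)-4-methyl-5-oxofuran-2(5H)-ylidene]propan-2-yl}spiro[4.5]dec-7-en-9-yl 3-phenylpropanoate
Conditions: C2-symmetric bis[2-(1-methoxyethyl)phenyl] diselenide (10 mol %; the enantiomer that gives the 9S ester), PhIO (1.5 equiv), 20 (3 equiv), 4 Å MS, CH2Cl2, −20 °C → rt
Reagents that add atoms: none
Why: Proposed new method: the diselenide is oxidised in the flask by PhI(O2CR)2 (formed from PhIO and 20) to a chiral arylseleninyl carboxylate ArSe(=O)O2CR (tetravalent selenium), which attacks only the electron-rich C7=C8 alkene in a hetero-ene reaction (Se to C7, hydrogen taken from ring C9–H as in SeO2 oxidations of 1-methylcyclohexenes), the allyl selenoxide then undergoes the suprafacial [2,3] shift that makes the C9–O bond and restores C7=C8, and the resulting divalent selenium allyl selenenate is reoxidised by PhI(O2CR)2 to a tetravalent selenium alkoxide bis(carboxylate) that passes one acyl group to the alkoxide oxygen, releasing the ester and the seleninyl carboxylate for the next turn; the chiral aryl group, reinforced by the substrate (the C9–H anti to the C4 arm of the spiro ring is the one removed), selects the face that gives 9S with the oxygen cis to C1; the closest known reaction types are the SeO2/t-BuOOH allylic hydroxylation (ene then [2,3]), SeO2 in Ac2O/AcOH giving allylic acetates, and diselenide catalysis driven by trivalent iodine oxidants.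

**Compound list**
1 | 3-methylcyclopent-2-en-1-one | CC1=CC(=O)CC1 | starting material
2 | bis{[(3S)-3-methylcyclopent-1-en-1-yl]oxy}diphenylsilane | C1(O[Si](c2ccccc2)(c2ccccc2)OC2=C[C@@H](C)CC2)=C[C@@H](C)CC1 | intermediate (not isolated)
3 | (2S,3S)-2-[(dimethylamino)methyl]-3-methylcyclopentan-1-one | O=C1CC[C@H](C)[C@H]1CN(C)C | intermediate
4 | {[(1S,2S)-2-methyl-5-oxocyclopentyl]methyl}trimethylammonium iodide | O=C1CC[C@H](C)[C@H]1C[N+](C)(C)C.[I-] | intermediate (not isolated)
5 | (3S)-3-methyl-2-methylidenecyclopentan-1-one | O=C1CC[C@H](C)C1=C | intermediate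
6 | isoprene (2-methylbuta-1,3-diene) | C=CC(C)=C | starting material
7 | (4S,5R)-4,8-dimethylspiro[4.5]dec-7-en-1-one | O=C1CC[C@H](C)[C@@]12CC=C(C)CC2 | intermediate
8 | (4S,5R)-4,8-dimethylspiro[4.5]deca-2,7-dien-1-one | O=C1C=C[C@H](C)[C@@]12CC=C(C)CC2 | intermediate
9 | (2S,3S,4R,5R)-2,3-epoxy-4,8-dimethylspiro[4.5]dec-7-en-1-one (epoxide oxygen trans to the 4-methyl) | O=C1[C@H]2O[C@H]2[C@H](C)[C@@]13CC=C(C)CC3 | intermediate
10 | hydrazone of 9 | NN=C1[C@H]2O[C@H]2[C@H](C)[C@@]13CC=C(C)CC3 | intermediate (not isolated)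
11 | (3R,4R,5S)-4,8-dimethylspiro[4.5]deca-1,7-dien-3-ol (OH trans to the 4-methyl) | C1=C[C@@H](O)[C@H](C)[C@@]12CC=C(C)CC2 | intermediate
12 | (3R,4R,5S)-3-(allyloxy)-4,8-dimethylspiro[4.5]deca-1,7-diene | C1=C[C@@H](OCC=C)[C@H](C)[C@@]12CC=C(C)CC2 | intermediate
13 | (3R,4R,5S)-4,8-dimethyl-3-[(1E)-prop-1-en-1-yloxy]spiro[4.5]deca-1,7-diene | C1=C[C@@H](O/C=C/C)[C@H](C)[C@@]12CC=C(C)CC2 | intermediate (not isolated)
14 | (2S)-2-[(1R,4S,5R)-4,8-dimethylspiro[4.5]deca-2,7-dien-1-yl]propanal | O=C[C@@H](C)[C@H]1C=C[C@H](C)[C@@]12CC=C(C)CC2 | intermediate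
15 | (2S)-2-[(1R,4S,5R)-4,8-dimethylspiro[4.5]dec-7-en-1-yl]propanal | O=C[C@@H](C)[C@H]1CC[C@H](C)[C@@]12CC=C(C)CC2 | intermediate
16 | 3-methylfuran-2(5H)-one | CC1=CCOC1=O | starting material
17 | tert-butyl(dimethyl)[(3-methylfuran-2-yl)oxy]silane | CC1=C(O[Si](C)(C)C(C)(C)C)OC=C1 | intermediate (not isolated)
18 | 5-{(2S)-1-[tert-butyl(dimethyl)silyloxy]-2-[(1R,4S,5R)-4,8-dimethylspiro[4.5]dec-7-en-1-yl]propyl}-3-methylfuran-2(5H)-one (mixture at the two new centres) | CC1=CC(OC1=O)C(O[Si](C)(C)C(C)(C)C)[C@@H](C)[C@H]2CC[C@H](C)[C@@]23CC=C(C)CC3 | intermediate (not isolated)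
19 | (5Z)-5-{(2S)-2-[(1R,4S,5R)-4,8-dimethylspiro[4.5]dec-7-en-1-yl]propylidene}-3-methylfuran-2(5H)-one | CC1=C/C(=C/[C@@H](C)[C@H]2CC[C@H](C)[C@@]23CC=C(C)CC3)OC1=O | intermediate
20 | 3-phenylpropanoic acid | OC(=O)CCc1ccccc1 | starting material
21 | (1R,4S,5S,9S)-4,8-dimethyl-1-{(2S)-1-[(2Z)-4-methyl-5-oxofuran-2(5H)-ylidene]propan-2-yl}spiro[4.5]dec-7-en-9-yl 3-phenylpropanoate | CC1=C/C(=C/[C@@H](C)[C@H]2CC[C@H](C)[C@@]23CC=C(C)[C@@H](OC(=O)CCc2ccccc2)C3)OC1=O | target

**Step count and risk**
Total step count: 11. Longest linear sequence: 11 (the route is linear from 1).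

The three steps most likely to fail:

Step 8 (Claisen rearrangement: the boat-over-chair preference that decides C2′ is predicted, not proven). The fallback sets out from 11 and comes back at 14. Compound 11 is acylated (propanoic anhydride, DMAP) to the propanoate ester F1. Ireland–Claisen rearrangement follows: LiN(i-Pr)2 in THF/DMPU at −78 °C, then Me3SiCl, gives the silyl ketene acetal F2 (CH3 cis to OSiMe3; without DMPU the other geometry forms, so either C2′ epimer can be reached whichever array operates). On warming this rearranges to the trimethylsilyl ester F3, which is hydrolysed on work-up to the carboxylic acid F4 (epimers separable at this stage). LiAlH4 reduces it to the primary alcohol F5, and Dess–Martin oxidation returns aldehyde 14.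

Step 10 (one-pot aldol/elimination on an aldehyde with an α-stereocentre: risk of C2′ epimerisation or alkene drift under DBU). The fallback sets out from 15 and comes back at 19. Ohira–Bestmann homologation (dimethyl (1-diazo-2-oxopropyl)phosphonate, K2CO3, MeOH, 0 °C) gives the terminal alkyne F6. PdCl2(PPh3)2/CuI/Et3N in MeCN at rt couples it with (Z)-3-iodo-2-methylacrylic acid (taken as a catalogue reagent) to the (Z)-enynoic acid F7 (not isolated). Its carboxylate adds anti across the alkyne (5-exo-dig), closing the lactone C–O bond and giving 19 as the Z isomer without strong base.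

Step 11 (the new allylic C–H acyloxylation: rate, site and face selectivity are unproven). The fallback uses known chemistry, sets out from 19 and comes back at 21. SeO2 (cat.)/t-BuOOH in CH2Cl2 hydroxylates C9 to the allylic alcohol F8 (both C9 epimers). Dess–Martin oxidation gives the carvone-type enone F9. Reduction with (R)-Me-CBS oxazaborolidine [(R)-1-methyl-3,3-diphenyltetrahydro-1H,3H-pyrrolo[1,2-c][1,3,2]oxazaborole] and catecholborane in toluene at −78 °C gives, under catalyst control, the (9S)-alcohol F10. Esterification with 20 (EDC·HCl, DMAP, CH2Cl2) gives 21.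

**Further compounds**
F1 | step 8 | (3R,4R,5S)-4,8-dimethylspiro[4.5]deca-1,7-dien-3-yl propanoate | C1=C[C@@H](OC(=O)CC)[C@H](C)[C@@]12CC=C(C)CC2
F2 | step 8 | trimethylsilyl ketene acetal of F1 (CH3 cis to OSiMe3) | C1=C[C@@H](O/C(O[Si](C)(C)C)=C/C)[C@H](C)[C@@]12CC=C(C)CC2
F3 | step 8 | trimethylsilyl (2S)-2-[(1R,4S,5R)-4,8-dimethylspiro[4.5]deca-2,7-dien-1-yl]propanoate | C[Si](C)(C)OC(=O)[C@@H](C)[C@H]1C=C[C@H](C)[C@@]12CC=C(C)CC2
F4 | step 8 | (2S)-2-[(1R,4S,5R)-4,8-dimethylspiro[4.5]deca-2,7-dien-1-yl]propanoic acid | OC(=O)[C@@H](C)[C@H]1C=C[C@H](C)[C@@]12CC=C(C)CC2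
F5 | step 8 | (2S)-2-[(1R,4S,5R)-4,8-dimethylspiro[4.5]deca-2,7-dien-1-yl]propan-1-ol | OC[C@@H](C)[C@H]1C=C[C@H](C)[C@@]12CC=C(C)CC2
F6 | step 10 | (1R,4S,5R)-1-[(2S)-but-3-yn-2-yl]-4,8-dimethylspiro[4.5]dec-7-ene | C#C[C@@H](C)[C@H]1CC[C@H](C)[C@@]12CC=C(C)CC2
F7 | step 10 | (2Z,6S)-6-[(1R,4S,5R)-4,8-dimethylspiro[4.5]dec-7-en-1-yl]-2-methylhept-2-en-4-ynoic acid | OC(=O)/C(C)=C\C#C[C@@H](C)[C@H]1CC[C@H](C)[C@@]12CC=C(C)CC2
F8 | step 11 | (5Z)-5-{(2S)-2-[(1R,4S,5S)-9-hydroxy-4,8-dimethylspiro[4.5]dec-7-en-1-yl]propylidene}-3-methylfuran-2(5H)-one (C9 epimer mixture) | CC1=C/C(=C/[C@@H](C)[C@H]2CC[C@H](C)[C@@]23CC=C(C)C(O)C3)OC1=O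
F9 | step 11 | (5Z)-5-{(2S)-2-[(1R,4S,5S)-4,8-dimethyl-9-oxospiro[4.5]dec-7-en-1-yl]propylidene}-3-methylfuran-2(5H)-one | CC1=C/C(=C/[C@@H](C)[C@H]2CC[C@H](C)[C@@]23CC=C(C)C(=O)C3)OC1=O
F10 | step 11 | (5Z)-5-{(2S)-2-[(1R,4S,5S,9S)-9-hydroxy-4,8-dimethylspiro[4.5]dec-7-en-1-yl]propylidene}-3-methylfuran-2(5H)-one | CC1=C/C(=C/[C@@H](C)[C@H]2CC[C@H](C)[C@@]23CC=C(C)[C@@H](O)C3)OC1=O
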